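The target is cut between the α-CH2 of the ketone and the β-carbon that bears the methyl group. In one operation an iridium-catalysed enantioselective allylic alkylation joins the silyl enol ether of an L-threonine-derived cis-epoxy methyl ketone to (E)-crotyl methyl carbonate, forming this bond and setting the β-stereocentre as a 1-methylallyl unit. It exploits that the CH(CH3)–CH2–CH2 segment up to the trisubstituted alkene is a masked but-3-en-2-yl group, and that a temporary oxirane ring over the carbinol and chlorine-bearing carbons allows enolisation only at the methyl carbon. The vinyl group is then joined to an (E)-vinyl iodide carrying both furan rings by B-alkyl Suzuki coupling; chloride opens the oxirane last.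

Key step: step 7

Remark: the sense of induction in step 7 follows the ligand antipode; the antipode that gives the (3S) centre is meant (written as (Sa,Sc,Sc)-L, its mirror image being used if the sense proves opposite). L = O,O'-(1,1'-binaphthalene-2,2'-diyl) N,N-bis[1-(2-methoxyphenyl)ethyl]phosphoramidite.

Step 1
Reactants: 1 L-threonine
Product: 2 (2S,3R)-2-bromo-3-hydroxybutanoic acid
Conditions: NaNO2, aq HBr (48 %), H2O, −5 → 0 °C
Reagents that add atoms: hydrobromic acid, Br
Why: Diazotisation of the α-amino acid in the presence of bromide should replace NH2 by Br with net retention (double inversion through the α-lactone), the standard amino acid to α-halo acid conversion, leaving the C3 carbinol centre untouched.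

Step 2
Reactants: 2 (2S,3R)-2-bromo-3-hydroxybutanoic acid
Product: 3 potassium (2R,3R)-3-methyloxirane-2-carboxylate
Conditions: KOH (2.1 equiv), EtOH, 0 °C → rt
Reagents that add atoms: potassium hydroxide, [K+].[OH-]
Why: Intramolecular Williamson ether synthesis, in which the C3 alkoxide displaces bromide at C2 with inversion, so that the threo bromohydrin should give the cis oxirane.

Step 3
Reactants: 3 potassium (2R,3R)-3-methyloxirane-2-carboxylate
Product: 4 (2R,3R)-N-methoxy-N,3-dimethyloxirane-2-carboxamide
Conditions: MeNH(OMe)·HCl, DCC, HOBt (0.1 equiv), CH2Cl2/MeCN, 0 °C → rt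
Reagents that add atoms: N,O-dimethylhydroxylamine hydrochloride, CNOC.Cl
Why: Carbodiimide amide coupling (Weinreb amide formation) in which the amine hydrochloride supplies the proton for the carboxylate; the oxirane stereocentres are not involved.

Step 4
Reactants: 4 (2R,3R)-N-methoxy-N,3-dimethyloxirane-2-carboxamide
Product: 5 1-[(2R,3R)-3-methyloxiran-2-yl]ethan-1-one
Conditions: MeMgBr, THF, −40 → 0 °C; aq NH4Cl
Reagents that add atoms: methylmagnesium bromide, C[Mg]Br
Why: Weinreb ketone synthesis, in which the chelated tetrahedral intermediate stops the addition at the ketone and the cold Grignard reagent should not open the oxirane.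

Step 5
Reactants: 5 1-[(2R,3R)-3-methyloxiran-2-yl]ethan-1-one
Product: 7 trimethyl({1-[(2R,3R)-3-methyloxiran-2-yl]ethenyl}oxy)silane, via lithium enolate 6 (not isolated)
Conditions: LiN(iPr)2, Me3SiCl (in situ quench), THF, −78 °C; pentane, filtration, distillation
Reagents that add atoms: chlorotrimethylsilane, C[Si](C)(C)Cl
Why: Kinetic enolisation with internal silyl trapping (silyl enol ether formation), which can only occur at the methyl group because enolisation toward the oxirane carbon would give a strained alkylidene-oxirane.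

Step 6
Reactants: 8 (2E)-but-2-en-1-ol
Product: 9 (2E)-but-2-en-1-yl methyl carbonate
Conditions: ClCO2Me, pyridine, CH2Cl2, 0 °C
Reagents that add atoms: methyl chloroformate, COC(=O)Cl
Why: Acylation of the primary allylic alcohol with a chloroformate (carbonate formation), with the (E) geometry unchanged.

Step 7
Reactants: 7 trimethyl({1-[(2R,3R)-3-methyloxiran-2-yl]ethenyl}oxy)silane; 9 (2E)-but-2-en-1-yl methyl carbonate
Product: 10 (3S)-3-methyl-1-[(2R,3R)-3-methyloxiran-2-yl]pent-4-en-1-one
Conditions: [Ir(cod)Cl]2 (2 mol %), (Sa,Sc,Sc)-L (4 mol %), CsF (0.4 equiv), ZnF2 (1.5 equiv), DME, 50 °C; 7 in 1.5-fold excess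
Reagents that add atoms: none
Why: The cyclometallated monovalent iridium–phosphoramidite catalyst ionises carbonate 9 (loss of CO2 and methoxide) to a (1-methylallyl)iridium cation, while fluoride and the released methoxide unmask enol silane 7 to a zinc enolate that attacks the methyl-bearing allyl terminus from the face opposite to the metal, forming the CH2–CH(CH3) bond. The closest known reaction type is the iridium-catalysed, branched-selective and enantioselective allylic alkylation of methyl-ketone silyl enol ethers promoted by CsF/ZnF2 (a Tsuji–Trost-type allylic substitution). No ring is closed. The new (3S) centre is set by the ligand, which fixes the allyl face bound to iridium; because the oxirane centres are remote, the minor facial isomer would be a separable diastereomer. The step needs attack at the substituted rather than the unsubstituted allyl terminus, which the intrinsic preference of this iridium catalyst class should secure, and C-allylation at the methyl carbon only, which the oxirane ring secures by forbidding enolisation on its side while being itself (a 2-oxy-substituted, cis-disubstituted vinyl epoxide) a poor substrate for ionisation. Double allylation should be held back by the excess of 7 and the substoichiometric soluble fluoride.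

Step 8
Reactants: 11 3-bromofuran; 12 4-bromofuran-2-carbaldehyde
Product: 14 (4-bromofuran-2-yl)(furan-3-yl)methanol, via furan-3-yllithium 13 (not isolated)
Conditions: 11, n-BuLi, Et2O, −78 °C; then 12, −78 °C; aq NH4Cl
Reagents that add atoms: none
Why: Bromine–lithium exchange at −78 °C (where 3-furyllithium does not isomerise) followed by 1,2-addition to the aldehyde, which is faster than exchange at the C4 bromide; the carbinol centre is racemic and is removed in step 9.

Step 9
Reactants: 14 (4-bromofuran-2-yl)(furan-3-yl)methanol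
Product: 15 4-bromo-2-(furan-3-ylmethyl)furan
Conditions: Et3SiH (4 equiv), CF3CO2H (3 equiv, added last), CH2Cl2, −30 → 0 °C
Reagents that add atoms: none
Why: Ionic hydrogenation, in which the carbocation stabilised by both furan rings is trapped by hydride from the silane held in excess at low temperature and high dilution.

Step 10
Reactants: 15 4-bromo-2-(furan-3-ylmethyl)furan; 16 (5-chloropent-1-yn-1-yl)trimethylsilane
Product: 19 2-(furan-3-ylmethyl)-4-(pent-4-yn-1-yl)furan, via Grignard reagent 17 (not isolated), via silylalkyne 18 (not isolated)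
Conditions: 16, Mg, THF, 50 °C; then 15, NiCl2(dppp) (3 mol %), THF, rt → 45 °C; then MeOH, K2CO3, rt
Reagents that add atoms: none
Why: Kumada–Tamao–Corriu coupling of the 3-bromofuran-type bromide with a primary alkyl Grignard reagent, followed in the same flask by methanolysis of the alkynyl–silicon bond.

Step 11
Reactants: 19 2-(furan-3-ylmethyl)-4-(pent-4-yn-1-yl)furan
Product: 21 2-(furan-3-ylmethyl)-4-[(4E)-5-iodo-4-methylpent-4-en-1-yl]furan, via alkenylalane 20 (not isolated)
Conditions: Me3Al (2.5 equiv), Cp2ZrCl2 (0.25 equiv), CH2Cl2, 0 °C → rt; then I2, THF, −30 → 0 °C; aq Na2S2O3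
Reagents that add atoms: trimethylaluminium, C[Al](C)C; iodine, II
Why: Negishi zirconium-catalysed carboalumination adds methyl and aluminium syn across the terminal alkyne (aluminium on the terminal carbon) and iodine replaces aluminium with retention, which should give the (E)-vinyl iodide.

Step 12
Reactants: 10 (3S)-3-methyl-1-[(2R,3R)-3-methyloxiran-2-yl]pent-4-en-1-one; 21 2-(furan-3-ylmethyl)-4-[(4E)-5-iodo-4-methylpent-4-en-1-yl]furan
Product: 23 (1RS,3R,6E)-10-[5-(furan-3-ylmethyl)furan-3-yl]-3,7-dimethyl-1-[(2S,3R)-3-methyloxiran-2-yl]dec-6-en-1-ol, via bis-boron adduct 22 (not isolated)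
Conditions: 9-BBN (2.5 equiv), THF, 0 °C → rt; then 21, PdCl2(dppf) (5 mol %), AsPh3 (10 mol %), Cs2CO3, DMF/H2O, rt; ethanolamine work-up
Reagents that add atoms: none
Why: B-alkyl Suzuki–Miyaura coupling in which 9-BBN hydroborates the vinyl group at its terminal carbon and deliberately also reduces the ketone to its borinate (any unreduced ketone converges in step 13), and the primary alkyl group is transferred to the vinyl iodide with retention of the (E) geometry.

Step 13
Reactants: 23 (1RS,3R,6E)-10-[5-(furan-3-ylmethyl)furan-3-yl]-3,7-dimethyl-1-[(2S,3R)-3-methyloxiran-2-yl]dec-6-en-1-ol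
Product: 24 (3R,6E)-10-[5-(furan-3-ylmethyl)furan-3-yl]-3,7-dimethyl-1-[(2R,3R)-3-methyloxiran-2-yl]dec-6-en-1-one
Conditions: DMP (1.3 equiv), pyridine, CH2Cl2, 0 °C → rt
Reagents that add atoms: none
Why: Dess–Martin oxidation should convert both carbinol epimers into one ketone under buffered conditions that leave the oxirane, the furans and the alkene intact.

Step 14
Reactants: 24 (3R,6E)-10-[5-(furan-3-ylmethyl)furan-3-yl]-3,7-dimethyl-1-[(2R,3R)-3-methyloxiran-2-yl]dec-6-en-1-one
Product: 25 (2S,3S,6R,9E)-2-chloro-13-[5-(furan-3-ylmethyl)furan-3-yl]-3-hydroxy-6,10-dimethyltridec-9-en-4-one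
Conditions: LiCl (5 equiv), AcOH (3 equiv), THF, rt; neutral work-up
Reagents that add atoms: lithium chloride, [Li+].[Cl-]
Why: Acid-assisted SN2 opening of the α,β-epoxy ketone by chloride at the methyl-bearing carbon remote from the carbonyl (attack next to the carbonyl is disfavoured electronically) with inversion, so the cis oxirane should give the syn (2S,3S) chlorohydrin, the carbinol centre keeping its configuration.

Compound list
1 | L-threonine, (2S,3R)-2-amino-3-hydroxybutanoic acid | C[C@@H](O)[C@H](N)C(=O)O | starting material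
2 | (2S,3R)-2-bromo-3-hydroxybutanoic acid | C[C@@H](O)[C@H](Br)C(=O)O | intermediate
3 | potassium (2R,3R)-3-methyloxirane-2-carboxylate | C[C@H]1O[C@H]1C(=O)[O-].[K+] | intermediate
4 | (2R,3R)-N-methoxy-N,3-dimethyloxirane-2-carboxamide | C[C@H]1O[C@H]1C(=O)N(C)OC | intermediate
5 | 1-[(2R,3R)-3-methyloxiran-2-yl]ethan-1-one | C[C@H]1O[C@H]1C(C)=O | intermediate
6 | lithium 1-[(2R,3R)-3-methyloxiran-2-yl]ethen-1-olate (formed in the flask) | C[C@H]1O[C@H]1C(=C)[O-].[Li+] | intermediate
7 | trimethyl({1-[(2R,3R)-3-methyloxiran-2-yl]ethenyl}oxy)silane | C[C@H]1O[C@H]1C(=C)O[Si](C)(C)C | intermediate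
8 | (2E)-but-2-en-1-ol | C/C=C/CO | starting material
9 | (2E)-but-2-en-1-yl methyl carbonate | C/C=C/COC(=O)OC | intermediate
10 | (3S)-3-methyl-1-[(2R,3R)-3-methyloxiran-2-yl]pent-4-en-1-one | C=C[C@@H](C)CC(=O)[C@@H]1O[C@@H]1C | intermediate
11 | 3-bromofuran | Brc1ccoc1 | starting material
12 | 4-bromofuran-2-carbaldehyde | O=Cc1cc(Br)co1 | starting material
13 | furan-3-yllithium (formed in the flask) | [Li]c1ccoc1 | intermediate
14 | (4-bromofuran-2-yl)(furan-3-yl)methanol, racemic | OC(c1ccoc1)c1cc(Br)co1 | intermediate
15 | 4-bromo-2-(furan-3-ylmethyl)furan | Brc1coc(Cc2ccoc2)c1 | intermediate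
16 | (5-chloropent-1-yn-1-yl)trimethylsilane | C[Si](C)(C)C#CCCCCl | starting material
17 | [5-(trimethylsilyl)pent-4-yn-1-yl]magnesium chloride (formed in the flask) | C[Si](C)(C)C#CCCC[Mg]Cl | intermediate
18 | trimethyl{5-[5-(furan-3-ylmethyl)furan-3-yl]pent-1-yn-1-yl}silane (formed in the flask) | C[Si](C)(C)C#CCCCc1coc(Cc2ccoc2)c1 | intermediate
19 | 2-(furan-3-ylmethyl)-4-(pent-4-yn-1-yl)furan | C#CCCCc1coc(Cc2ccoc2)c1 | intermediate
20 | dimethyl{(1E)-5-[5-(furan-3-ylmethyl)furan-3-yl]-2-methylpent-1-en-1-yl}alumane (formed in the flask) | C/C(=C\[Al](C)C)CCCc1coc(Cc2ccoc2)c1 | intermediate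
21 | 2-(furan-3-ylmethyl)-4-[(4E)-5-iodo-4-methylpent-4-en-1-yl]furan | C/C(=C\I)CCCc1coc(Cc2ccoc2)c1 | intermediate
22 | bis-boron adduct of 10: 9-BBN on the terminal chain carbon and on the carbinol oxygen, carbinol centre as a mixture (formed in the flask) | B1(C2CCCC1CCC2)CC[C@@H](C)CC(OB1C2CCCC1CCC2)[C@@H]1O[C@@H]1C | intermediate
23 | (1RS,3R,6E)-10-[5-(furan-3-ylmethyl)furan-3-yl]-3,7-dimethyl-1-[(2S,3R)-3-methyloxiran-2-yl]dec-6-en-1-ol | C/C(=C\CC[C@@H](C)CC(O)[C@@H]1O[C@@H]1C)CCCc1coc(Cc2ccoc2)c1 | intermediate
24 | (3R,6E)-10-[5-(furan-3-ylmethyl)furan-3-yl]-3,7-dimethyl-1-[(2R,3R)-3-methyloxiran-2-yl]dec-6-en-1-one | C/C(=C\CC[C@@H](C)CC(=O)[C@@H]1O[C@@H]1C)CCCc1coc(Cc2ccoc2)c1 | intermediate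
25 | (2S,3S,6R,9E)-2-chloro-13-[5-(furan-3-ylmethyl)furan-3-yl]-3-hydroxy-6,10-dimethyltridec-9-en-4-one | C/C(=C\CC[C@@H](C)CC(=O)[C@H](O)[C@H](C)Cl)CCCc1coc(Cc2ccoc2)c1 | target

Total step count: 14. Longest linear sequence: 9 steps (steps 1, 2, 3, 4, 5, 7, 12, 13, 14).

Steps most likely to fail

Step 7. With methyl as the smallest possible allyl substituent, attack may drift to the unsubstituted terminus and facial discrimination may weaken; the unmasked enolate may also self-condense or attack its own oxirane in a Favorskii-type closure. The fallback sets out from 5 and comes back at 10. Commercial (2R)-but-3-en-2-ol is converted with methyl chloroformate and pyridine into (2R)-but-3-en-2-yl methyl carbonate F1. Ketone 5 is deprotonated with LiN(SiMe3)2 (THF, −78 °C) to the lithium enolate 6 and transmetallated with CuI to the copper enolate of 5 F2. The rhodium-catalysed allylic alkylation (RhCl(PPh3)3, P(OMe)3, THF, −10 °C → rt) should then replace the secondary carbonate with overall retention and without allyl transposition, so the centre is carried over from the enantiopure carbonate and 10 results.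

Step 12. Once the borinate is hydrolysed in the aqueous base, the alkoxide next to the oxirane may shift the ring onto itself (Payne rearrangement), and the oxygen-bound boron may slow alkyl transfer so that protodeboronation competes. The fallback sets out from 10 and comes back at 23. Ketone 10 is reduced with NaBH4 (MeOH, 0 °C) to the epoxy alcohol (1RS,3S)-3-methyl-1-(3-methyloxiran-2-yl)pent-4-en-1-ol F3, which is silylated (Et3SiCl, imidazole, DMF) to the triethylsilyl ether of F3 F4. Hydroboration with 1.2 equiv of 9-BBN gives the B-alkyl-9-BBN derivative of F4 F5, which is coupled with 21 under the palladium conditions of step 12 to the silyl ether of 23 F6; Bu4NF in THF then frees 23. No alkoxide meets base in this sequence.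

Step 14. Chloride may attack the oxirane carbon next to the carbonyl, or the opening may be so slow that forcing acid degrades the furans or adds HCl to the trisubstituted alkene; the product can also lose HCl on contact with base. The fallback sets out from 10 and comes back at 25. The oxirane of 10 is opened before the furans are present (HCl in Et2O, −30 °C, where stronger or chelating conditions are tolerable and a regioisomer can be removed) to (2S,3S,6S)-2-chloro-3-hydroxy-6-methyloct-7-en-4-one F7, which is protected (t-BuMe2SiOTf, 2,6-lutidine, CH2Cl2, −78 °C) as the tert-butyldimethylsilyl ether of F7 F8. 9-BBN (2.5 equiv) gives the bis-boron adduct of F8 F9, which is coupled with 21 without water (PdCl2(dppf), AsPh3, anhydrous K3PO4, DMF, 50 °C; neutral work-up) to the silyl-protected chloro alcohol F10. DMP/pyridine oxidises it to the silyl-protected chloro ketone F11, and HF·pyridine in THF removes the silyl group to give 25.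

Further compounds
F1 | step 7 | (2R)-but-3-en-2-yl methyl carbonate | C=C[C@@H](C)OC(=O)OC
F2 | step 7 | copper enolate of 5 | C[C@H]1O[C@H]1C(=C)O[Cu]
F3 | step 12 | (1RS,3S)-3-methyl-1-(3-methyloxiran-2-yl)pent-4-en-1-ol, oxirane centres as in 10 | C=C[C@@H](C)CC(O)[C@@H]1O[C@@H]1C
F4 | step 12 | triethylsilyl ether of F3 | C=C[C@@H](C)CC(O[Si](CC)(CC)CC)[C@@H]1O[C@@H]1C
F5 | step 12 | B-alkyl-9-BBN derivative of F4 | B1(C2CCCC1CCC2)CC[C@@H](C)CC(O[Si](CC)(CC)CC)[C@@H]1O[C@@H]1C
F6 | step 12 | triethylsilyl ether of 23 | C/C(=C\CC[C@@H](C)CC(O[Si](CC)(CC)CC)[C@@H]1O[C@@H]1C)CCCc1coc(Cc2ccoc2)c1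
F7 | step 14 | (2S,3S,6S)-2-chloro-3-hydroxy-6-methyloct-7-en-4-one | C=C[C@@H](C)CC(=O)[C@H](O)[C@H](C)Cl
F8 | step 14 | tert-butyldimethylsilyl ether of F7 | C=C[C@@H](C)CC(=O)[C@H](O[Si](C)(C)C(C)(C)C)[C@H](C)Cl
F9 | step 14 | bis-boron adduct of F8 (9-BBN on the terminal carbon and on the carbinol oxygen) | B1(C2CCCC1CCC2)CC[C@@H](C)CC(OB1C2CCCC1CCC2)[C@H](O[Si](C)(C)C(C)(C)C)[C@H](C)Cl
F10 | step 14 | silyl-protected chloro alcohol (C4 carbinol of the 3-O-silyl ether of 25) | C/C(=C\CC[C@@H](C)CC(O)[C@H](O[Si](C)(C)C(C)(C)C)[C@H](C)Cl)CCCc1coc(Cc2ccoc2)c1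
F11 | step 14 | silyl-protected chloro ketone (3-O-tert-butyldimethylsilyl ether of 25) | C/C(=C\CC[C@@H](C)CC(=O)[C@H](O[Si](C)(C)C(C)(C)C)[C@H](C)Cl)CCCc1coc(Cc2ccoc2)c1
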